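Trisphaerolide A is a δ-lactone (ring atoms O1, C2(=O), C3, C4, C5, C6) whose C6 is fully substituted: it holds CH3, O1, C5 and the first carbon, C1', of the C1'–C12' side chain. The route rests on disconnecting C6–C1'. C6 is carried as a secondary C6–H carbinol of known configuration, esterified as a hindered 2,4,6-triisopropylbenzoate; lithiation, capture by the side-chain boronic ester, stereospecific 1,2-migration and oxidation then replace that hydrogen by the whole chain and deliver the C6 tertiary alcohol in one flask. The precursor is an open-chain benzoate with C4 already set and the C4 and C2 oxygens tied in one acetonide; its partner is a neopentyl glycol boronate.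

Key step: step 11

Remark: lactone numbering (O1, C2–C6, chain C1'–C12') is used for all intermediates; the CIP letter at C4 switches between S and R along the route only because neighbouring groups change priority, the spatial arrangement staying the same.

Step 1
Reactants: 1 ethyl (3S)-3-hydroxybutanoate
Product: 2 ethyl (3S)-3-(benzyloxy)butanoate
Conditions: BnOC(=NH)CCl3, TfOH (cat.), cyclohexane/CH2Cl2, rt
Reagents that add atoms: benzyl 2,2,2-trichloroacetimidate, ClC(Cl)(Cl)C(=N)OCc1ccccc1
Why: Acid-catalysed O-benzylation by a trichloroacetimidate needs no base, so the β-hydroxy ester should neither eliminate nor undergo retro-aldol cleavage, and the carbinol centre is not touched.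

Step 2
Reactants: 2 ethyl (3S)-3-(benzyloxy)butanoate
Product: 4 (4S)-4-(benzyloxy)pentan-2-one, via Weinreb amide 3 (not isolated)
Conditions: MeNHOMe·HCl, i-PrMgCl, THF, −20 °C; then MeMgBr, −20 → 0 °C; aq NH4Cl
Reagents that add atoms: methylmagnesium bromide, C[Mg]Br; N,O-dimethylhydroxylamine hydrochloride, CNOC.Cl (its N(OMe)Me group is carried by 3 only)
Why: Weinreb ketone synthesis run in one flask: the magnesium amide turns the ester into amide 3, and MeMgBr adds only once because the chelated tetrahedral adduct survives until the quench.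

Step 3
Reactants: 4 (4S)-4-(benzyloxy)pentan-2-one; 5 allyltrimethylsilane
Product: 6 (4S,6S)-6-(benzyloxy)-4-methylhept-1-en-4-ol
Conditions: TiCl4, CH2Cl2, −78 °C; then 5, −78 °C; H2O
Reagents that add atoms: none
Why: Chelation-controlled Hosomi–Sakurai allylation: TiCl4 locks the ketone and benzyloxy oxygens in a six-membered chelate and the allylsilane should attack the carbonyl face remote from the methyl group on the benzyloxy carbon, which sets the new tertiary carbinol (C4) as 4S, 1,3-anti to the ether oxygen.

Step 4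
Reactants: 6 (4S,6S)-6-(benzyloxy)-4-methylhept-1-en-4-ol
Product: 9 (3S,5S)-5-(benzyloxy)-3-methylhexane-1,3-diol, via ozonide 7 (not isolated), via hydroxy aldehyde 8 (not isolated)
Conditions: O3, CH2Cl2, −78 °C; then NaBH4, MeOH, −78 °C → rt
Reagents that add atoms: ozone, [O-][O+]=O
Why: Ozonolysis of the terminal alkene with reductive work-up in the same flask gives the primary alcohol, so the retro-aldol-prone β-hydroxy aldehyde is never handled, and no stereocentre is affected.

Step 5
Reactants: 9 (3S,5S)-5-(benzyloxy)-3-methylhexane-1,3-diol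
Product: 10 (4S)-4-[(2S)-2-(benzyloxy)propyl]-2,2,4-trimethyl-1,3-dioxane
Conditions: Me2C(OMe)2, PPTS (cat.), CH2Cl2, rt
Reagents that add atoms: 2,2-dimethoxypropane, COC(C)(C)OC
Why: Acid-catalysed transacetalisation (acetonide formation) ties the primary and the tertiary hydroxyl into one six-membered ketal that is inert to base, hydride and organolithium reagents.

Step 6
Reactants: 10 (4S)-4-[(2S)-2-(benzyloxy)propyl]-2,2,4-trimethyl-1,3-dioxane
Product: 11 (2S)-1-[(4S)-2,2,4-trimethyl-1,3-dioxan-4-yl]propan-2-ol
Conditions: H2 (1 atm), Pd/C, EtOAc, rt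
Reagents that add atoms: none
Why: Catalytic hydrogenolysis cleaves the benzyl ether at the benzylic C–O bond under neutral conditions, leaving the acetonide and the carbinol configuration unchanged.

Step 7
Reactants: 11 (2S)-1-[(4S)-2,2,4-trimethyl-1,3-dioxan-4-yl]propan-2-ol
Product: 13 (2S)-1-[(4S)-2,2,4-trimethyl-1,3-dioxan-4-yl]propan-2-yl 2,4,6-triisopropylbenzoate, via sodium alkoxide 12 (not isolated)
Conditions: NaH, THF, 0 °C → rt; then 2,4,6-(i-Pr)3C6H2COCl, 50 °C
Reagents that add atoms: 2,4,6-triisopropylbenzoyl chloride, CC(C)c1cc(C(C)C)c(C(Cl)=O)c(C(C)C)c1; sodium hydride, [Na+].[H-] (its sodium is carried by 12 only)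
Why: O-Acylation of a preformed alkoxide by the hindered aroyl chloride takes place at oxygen, so C6 keeps its S configuration, and an acetonide, unlike a neighbouring silyl ether, cannot migrate to the alkoxide.

Step 8
Reactants: 14 undec-10-yn-1-ol
Product: 15 11-bromoundec-1-yne
Conditions: CBr4, PPh3, CH2Cl2, 0 °C → rt
Reagents that add atoms: carbon tetrabromide, BrC(Br)(Br)Br
Why: Appel reaction: the alkoxyphosphonium ion is displaced by bromide at the primary carbon, and the terminal alkyne is inert.

Step 9
Reactants: 15 11-bromoundec-1-yne; 16 benzyl bromide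
Product: 18 [(2E)-12-bromododec-2-en-1-yl]benzene, via alkenylzirconocene 17 (not isolated)
Conditions: Cp2Zr(H)Cl, THF, rt; then 16, Pd(PPh3)4 (cat.), rt → 40 °C
Reagents that add atoms: zirconocene chloride hydride Cp2Zr(H)Cl, [H][Zr](Cl)(C1C=CC=C1)C1C=CC=C1 (its Cp2ZrCl unit is carried by 17 only)
Why: Hydrozirconation adds Zr–H syn across the terminal alkyne with zirconium at the terminal carbon, and the palladium-catalysed Negishi-type coupling of the alkenylzirconocene with benzyl bromide proceeds with retention, so the E alkene should result while the primary alkyl bromide stays untouched.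

Step 10
Reactants: 18 [(2E)-12-bromododec-2-en-1-yl]benzene
Product: 19 5,5-dimethyl-2-[(10E)-12-phenyldodec-10-en-1-yl]-1,3,2-dioxaborinane
Conditions: B2neop2, CuI (cat.), PPh3 (cat.), LiOMe, DMF, rt
Reagents that add atoms: bis(neopentyl glycolato)diboron (B2neop2), CC1(C)COB(OC1)B1OCC(C)(C)CO1
Why: Copper-catalysed borylation of a primary alkyl bromide: a copper boryl species made from CuI, LiOMe and the diboron substitutes bromide at C1' without engaging the remote internal alkene, and the unhindered neopentyl glycol ester is installed because a pinacol ester would be a poorer trap for the hindered carbanion of step 11.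

Step 11
Reactants: 13 (2S)-1-[(4S)-2,2,4-trimethyl-1,3-dioxan-4-yl]propan-2-yl 2,4,6-triisopropylbenzoate; 19 5,5-dimethyl-2-[(10E)-12-phenyldodec-10-en-1-yl]-1,3,2-dioxaborinane
Product: 23 (2R,12E)-2-methyl-14-phenyl-1-[(4S)-2,2,4-trimethyl-1,3-dioxan-4-yl]tetradec-12-en-2-ol, via lithiated benzoate 20 (not isolated), via boronate complex 21 (not isolated), via tertiary boronic ester 22 (not isolated)
Conditions: s-BuLi, TMEDA, CPME, −60 °C; then 19, −60 → 50 °C; then NaOH, H2O2, THF/H2O, 0 °C → rt
Reagents that add atoms: hydrogen peroxide, OO; sec-butyllithium, CCC(C)[Li] (its lithium is carried by 20 and 21 only)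
Why: s-BuLi/TMEDA, held by the benzoate carbonyl, removes the C6 hydrogen with retention to give the configurationally stable, carbonyl-chelated α-oxy organolithium 20, which adds to the boron of 19 with retention to give complex 21; on warming, C1' shifts from boron to C6 anti to the departing triisopropylbenzoate (inversion at C6) to give 22, and alkaline H2O2 then replaces boron by OH with retention. The closest known reaction type is the lithiation–borylation of secondary dialkyl 2,4,6-triisopropylbenzoates with primary neopentyl glycol boronic esters to tertiary boronic esters and alcohols, of which 13 is a more hindered member because C4 is quaternary. No ring is closed. The one new stereocentre, C6, is controlled only by the configuration of the C6–H ester, which stems from the hydroxybutanoate carbon: hydrogen is replaced by C1' with oxygen on the same face, so (S)-13 should give the 6R carbinol whatever the configuration at C4. The step needs deprotonation at C6 alone and irreversible trapping of the carbanion; the first is secured by the directing ester carbonyl, the bulky aryl group that blocks acyl transfer and the absence of other acidic sites (an acetonide in place of silyl ethers), the second by the unhindered neopentyl glycol ester, and adding 19 only to preformed 20 keeps s-BuLi away from the allylic-benzylic CH2 of the chain.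

Step 12
Reactants: 23 (2R,12E)-2-methyl-14-phenyl-1-[(4S)-2,2,4-trimethyl-1,3-dioxan-4-yl]tetradec-12-en-2-ol
Product: 24 (3S,5R,15E)-3,5-dimethyl-17-phenylheptadec-15-ene-1,3,5-triol
Conditions: AcOH/THF/H2O, 40 °C
Reagents that add atoms: none
Why: Mild aqueous acid hydrolyses the isopropylidene ketal (acetonide cleavage) without ionising the tertiary carbinols or moving the disubstituted alkene.

Step 13
Reactants: 24 (3S,5R,15E)-3,5-dimethyl-17-phenylheptadec-15-ene-1,3,5-triol
Product: 27 trisphaerolide A [(4R,6R)-4-hydroxy-4,6-dimethyl-6-[(10E)-12-phenyldodec-10-en-1-yl]oxan-2-one], via hydroxy aldehyde 25 (not isolated), via lactol 26 (not isolated)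
Conditions: TEMPO (cat.), PhI(OAc)2, CH2Cl2, rt
Reagents that add atoms: none
Why: Oxidative lactonisation of a 1,5-diol: the oxoammonium ion from TEMPO oxidises only the primary alcohol, the aldehyde is captured by the tertiary C6 hydroxyl as a six-membered lactol, and a second oxidation gives the δ-lactone, while the tertiary hydroxyls and the alkene are not oxidised under these conditions.

Compound list

1 | ethyl (3S)-3-hydroxybutanoate | C[C@H](O)CC(=O)OCC | starting material
2 | ethyl (3S)-3-(benzyloxy)butanoate | C[C@H](OCc1ccccc1)CC(=O)OCC | intermediate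
3 | (3S)-3-(benzyloxy)-N-methoxy-N-methylbutanamide | C[C@H](OCc1ccccc1)CC(=O)N(C)OC | intermediate
4 | (4S)-4-(benzyloxy)pentan-2-one | C[C@H](OCc1ccccc1)CC(C)=O | intermediate
5 | allyltrimethylsilane | C=CC[Si](C)(C)C | starting material
6 | (4S,6S)-6-(benzyloxy)-4-methylhept-1-en-4-ol | C[C@H](OCc1ccccc1)C[C@@](C)(O)CC=C | intermediate
7 | 3-[(2R,4S)-4-(benzyloxy)-2-hydroxy-2-methylpentyl]-1,2,4-trioxolane (both configurations at the ring carbon) | C[C@H](OCc1ccccc1)C[C@@](C)(O)CC1OCOO1 | intermediate
8 | (3R,5S)-5-(benzyloxy)-3-hydroxy-3-methylhexanal | C[C@H](OCc1ccccc1)C[C@@](C)(O)CC=O | intermediate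
9 | (3S,5S)-5-(benzyloxy)-3-methylhexane-1,3-diol | C[C@H](OCc1ccccc1)C[C@@](C)(O)CCO | intermediate
10 | (4S)-4-[(2S)-2-(benzyloxy)propyl]-2,2,4-trimethyl-1,3-dioxane | C[C@H](OCc1ccccc1)C[C@]1(C)CCOC(C)(C)O1 | intermediate
11 | (2S)-1-[(4S)-2,2,4-trimethyl-1,3-dioxan-4-yl]propan-2-ol | C[C@H](O)C[C@]1(C)CCOC(C)(C)O1 | intermediate
12 | sodium (2S)-1-[(4S)-2,2,4-trimethyl-1,3-dioxan-4-yl]propan-2-olate | [Na+].C[C@H]([O-])C[C@]1(C)CCOC(C)(C)O1 | intermediate
13 | (2S)-1-[(4S)-2,2,4-trimethyl-1,3-dioxan-4-yl]propan-2-yl 2,4,6-triisopropylbenzoate | C[C@H](OC(=O)c1c(C(C)C)cc(C(C)C)cc1C(C)C)C[C@]1(C)CCOC(C)(C)O1 | intermediate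
14 | undec-10-yn-1-ol | C#CCCCCCCCCCO | starting material
15 | 11-bromoundec-1-yne | C#CCCCCCCCCCBr | intermediate
16 | benzyl bromide | BrCc1ccccc1 | starting material
17 | [(1E)-11-bromoundec-1-en-1-yl]chlorobis(cyclopentadienyl)zirconium | BrCCCCCCCCC/C=C/[Zr](Cl)(C1C=CC=C1)C1C=CC=C1 | intermediate
18 | [(2E)-12-bromododec-2-en-1-yl]benzene | BrCCCCCCCCC/C=C/Cc1ccccc1 | intermediate
19 | 5,5-dimethyl-2-[(10E)-12-phenyldodec-10-en-1-yl]-1,3,2-dioxaborinane | CC1(C)COB(CCCCCCCCC/C=C/Cc2ccccc2)OC1 | intermediate
20 | (2S)-2-lithio-1-[(4S)-2,2,4-trimethyl-1,3-dioxan-4-yl]propan-2-yl 2,4,6-triisopropylbenzoate | C[C@]([Li])(OC(=O)c1c(C(C)C)cc(C(C)C)cc1C(C)C)C[C@]1(C)CCOC(C)(C)O1 | intermediate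
21 | lithium (2,2-dimethylpropane-1,3-diolato)[(10E)-12-phenyldodec-10-en-1-yl]{(2S)-2-[(2,4,6-triisopropylbenzoyl)oxy]-1-[(4S)-2,2,4-trimethyl-1,3-dioxan-4-yl]propan-2-yl}borate | [Li+].C[C@]([B-]1(CCCCCCCCC/C=C/Cc2ccccc2)OCC(C)(C)CO1)(OC(=O)c1c(C(C)C)cc(C(C)C)cc1C(C)C)C[C@]1(C)CCOC(C)(C)O1 | intermediate
22 | 5,5-dimethyl-2-{(2S,12E)-2-methyl-14-phenyl-1-[(4R)-2,2,4-trimethyl-1,3-dioxan-4-yl]tetradec-12-en-2-yl}-1,3,2-dioxaborinane | C[C@](CCCCCCCCC/C=C/Cc1ccccc1)(B1OCC(C)(C)CO1)C[C@]1(C)CCOC(C)(C)O1 | intermediate
23 | (2R,12E)-2-methyl-14-phenyl-1-[(4S)-2,2,4-trimethyl-1,3-dioxan-4-yl]tetradec-12-en-2-ol | C[C@@](O)(CCCCCCCCC/C=C/Cc1ccccc1)C[C@]1(C)CCOC(C)(C)O1 | intermediate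
24 | (3S,5R,15E)-3,5-dimethyl-17-phenylheptadec-15-ene-1,3,5-triol | C[C@@](O)(CCCCCCCCC/C=C/Cc1ccccc1)C[C@@](C)(O)CCO | intermediate
25 | (3R,5R,15E)-3,5-dihydroxy-3,5-dimethyl-17-phenylheptadec-15-enal | C[C@@](O)(CCCCCCCCC/C=C/Cc1ccccc1)C[C@@](C)(O)CC=O | intermediate
26 | (4R,6R)-4,6-dimethyl-6-[(10E)-12-phenyldodec-10-en-1-yl]oxane-2,4-diol (both anomers) | C[C@]1(O)CC(O)O[C@](C)(CCCCCCCCC/C=C/Cc2ccccc2)C1 | intermediate
27 | trisphaerolide A, (4R,6R)-4-hydroxy-4,6-dimethyl-6-[(10E)-12-phenyldodec-10-en-1-yl]oxan-2-one | C[C@]1(O)CC(=O)O[C@](C)(CCCCCCCCC/C=C/Cc2ccccc2)C1 | target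

Total step count: 13.
Longest linear sequence: 10 steps (steps 1–7, then 11–13, from ethyl (3S)-3-hydroxybutanoate); the side-chain branch is steps 8–10.

Steps most likely to fail

1. Step 11. Deprotonation at C6 may be slow next to the quaternary C4, or the hindered carbanion may add to boron reversibly and decompose before the 1,2-shift, so that little C6–C1' bond is formed. The fallback sets out from alcohol 11 and bromide 18 and comes back at 23. Alcohol 11 would be oxidised with Dess–Martin periodinane (NaHCO3, CH2Cl2) to the methyl ketone 1-[(4S)-2,2,4-trimethyl-1,3-dioxan-4-yl]propan-2-one F1. Bromide 18 would be turned with Mg in THF into [(10E)-12-phenyldodec-10-en-1-yl]magnesium bromide F2, which would be added to F1 in the presence of anhydrous CeCl3 at −78 °C. This carbonyl addition has no built-in control at C6; it should give 23 together with its C6 epimer (2S,12E)-2-methyl-14-phenyl-1-[(4S)-2,2,4-trimethyl-1,3-dioxan-4-yl]tetradec-12-en-2-ol F3, to be separated by chromatography before step 12. Stereospecificity is given up in exchange for a very reliable bond formation.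

2. Step 3. If the titanium chelate is incompletely formed or an open-chain pathway competes, facial selectivity at the ketone would be poor and both C4 epimers would form. The fallback sets out from ketone 4 and comes back at diol 9, replacing substrate control by reagent control. Horner–Wadsworth–Emmons olefination of 4 (triethyl phosphonoacetate, NaH, THF) would give ethyl (2E,5S)-5-(benzyloxy)-3-methylhex-2-enoate F4, from which the minor isomer ethyl (2Z,5S)-5-(benzyloxy)-3-methylhex-2-enoate F5 would be removed by chromatography. DIBAL-H reduction would give (2E,5S)-5-(benzyloxy)-3-methylhex-2-en-1-ol F6. Sharpless epoxidation with Ti(Oi-Pr)4, D-(−)-diethyl tartrate and t-BuOOH should give [(2R,3R)-3-[(2S)-2-(benzyloxy)propyl]-3-methyloxiran-2-yl]methanol F7. Red-Al, which delivers hydride to C2 of 2,3-epoxy alcohols, would then open F7 to the 1,3-diol 9 with the tertiary C–O bond untouched.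

3. Step 13. The aldehyde may not be captured quickly enough by the hindered tertiary C6 hydroxyl and may then suffer retro-aldol cleavage or loss of water at C4, or the oxidation may stall at the lactol stage. The fallback sets out from triol 24 and comes back at 27, going through the carboxylic acid instead of the lactol. The primary alcohol would be oxidised fully with TEMPO/PhI(OAc)2 in MeCN/H2O, where the aldehyde is hydrated and oxidised on, to give (3R,5R,15E)-3,5-dihydroxy-3,5-dimethyl-17-phenylheptadec-15-enoic acid F8. The δ-lactone would then be closed by carbodiimide activation (EDC·HCl, DMAP (cat.), CH2Cl2); six-membered ring closure by the C6 hydroxyl is favoured over four-membered closure by the C4 hydroxyl.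

Further compounds

F1 | step 11 | 1-[(4S)-2,2,4-trimethyl-1,3-dioxan-4-yl]propan-2-one | CC(=O)C[C@]1(C)CCOC(C)(C)O1
F2 | step 11 | [(10E)-12-phenyldodec-10-en-1-yl]magnesium bromide | Br[Mg]CCCCCCCCC/C=C/Cc1ccccc1
F3 | step 11 | (2S,12E)-2-methyl-14-phenyl-1-[(4S)-2,2,4-trimethyl-1,3-dioxan-4-yl]tetradec-12-en-2-ol | C[C@](O)(CCCCCCCCC/C=C/Cc1ccccc1)C[C@]1(C)CCOC(C)(C)O1
F4 | step 3 | ethyl (2E,5S)-5-(benzyloxy)-3-methylhex-2-enoate | CCOC(=O)/C=C(\C)C[C@H](C)OCc1ccccc1
F5 | step 3 | ethyl (2Z,5S)-5-(benzyloxy)-3-methylhex-2-enoate | CCOC(=O)/C=C(/C)C[C@H](C)OCc1ccccc1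
F6 | step 3 | (2E,5S)-5-(benzyloxy)-3-methylhex-2-en-1-ol | OC/C=C(\C)C[C@H](C)OCc1ccccc1
F7 | step 3 | [(2R,3R)-3-[(2S)-2-(benzyloxy)propyl]-3-methyloxiran-2-yl]methanol | OC[C@H]1O[C@]1(C)C[C@H](C)OCc1ccccc1
F8 | step 13 | (3R,5R,15E)-3,5-dihydroxy-3,5-dimethyl-17-phenylheptadec-15-enoic acid | C[C@@](O)(CCCCCCCCC/C=C/Cc1ccccc1)C[C@@](C)(O)CC(O)=O
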